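**Plan**
- Retrosynthesis: ring C is opened at O1–C2 and C4–C4a together, giving aryl cinnamate 24, in which the acyl carbon C4 is parked on O1 (an ester bond absent from the target) and C4a carries iodine. 24 is cut at that ester into ring A phenol 18 and ring B acid 23, and 18 at the ArCH2–lavandulyl bond.
- Forward: (S)-lavandulyl iodide is joined to MOM-protected phloroglucinol through its cuprate, ring A is iodinated and its oxygens differentiated so that only O1 is free, acid 23 is esterified onto O1, ring C is closed last, then desilylation.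
- Enabling feature: in ring A, C4a is the ortho neighbour of C8a–O1, so a carbanion at C4a reaches the acyl carbon held on O1 across the array C4a, C8a, O1, C4. The 1,3 O→C acyl shift makes C4–C4a and frees O1, which then closes the six-membered ring O1, C8a, C4a, C4, C3, C2 onto the enone β-carbon C2.
- Regiochemistry (8- versus 6-lavandulyl) follows from the tether: the oxygen that carried the acyl group is the only free phenol.
- Stereochemistry: the lavandulyl centre comes from an auxiliary-controlled deconjugative prenylation (step 2), C2 from the catalyst-controlled oxa-Michael closure (step 13).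

Key step: step 13

Assumption: the sense of induction of the cinchona thiourea on chalcone 27 is assigned by analogy only; if the quinidine-derived catalyst favours the (2R) epimer, its quinine-derived pseudoenantiomer is used under the same conditions. "Lavandulyl" stands for 5-methyl-2-(prop-1-en-2-yl)hex-4-en-1-yl.

**Step 1**
Reactants: 1 (S)-4-benzyloxazolidin-2-one; 2 3-methylbut-2-enoyl chloride
Product: 4 (S)-4-benzyl-3-(3-methylbut-2-enoyl)oxazolidin-2-one, via lithium oxazolidinide 3 (not isolated)
Conditions: n-BuLi, THF, −78 °C; then 2, −78 to 0 °C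
Reagents that add atoms: none
Why: N-acylation of the lithiated Evans auxiliary, run cold so that the acid chloride does not form a vinylketene and the conjugated enoyl imide results.

**Step 2**
Reactants: 4 (S)-4-benzyl-3-(3-methylbut-2-enoyl)oxazolidin-2-one; 5 prenyl bromide (1-bromo-3-methylbut-2-ene)
Product: 7 (S)-4-benzyl-3-[(2S)-5-methyl-2-(prop-1-en-2-yl)hex-4-enoyl]oxazolidin-2-one, via sodium dienolate 6 (not isolated)
Conditions: NaHMDS, THF, −78 °C; then 5, −78 to −40 °C
Reagents that add atoms: none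
Why: Evans asymmetric alkylation in its deconjugative form: γ-deprotonation gives the chelated (Z)-dienolate, which should be alkylated at the α-carbon on the face away from the benzyl group, setting the (S) centre and leaving the isopropenyl group.

**Step 3**
Reactants: 7 (S)-4-benzyl-3-[(2S)-5-methyl-2-(prop-1-en-2-yl)hex-4-enoyl]oxazolidin-2-one
Product: 8 (S)-lavandulol [(2S)-5-methyl-2-(prop-1-en-2-yl)hex-4-en-1-ol]
Conditions: LiBH4, H2O (1 equiv), Et2O, 0 °C
Reagents that add atoms: none
Why: Reductive cleavage of the N-acyl oxazolidinone by hydride is faster than enolisation, so the α-centre and the β,γ-position of the alkene should be kept and the auxiliary recovered.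

**Step 4**
Reactants: 8 (S)-lavandulol
Product: 9 (S)-lavandulyl iodide [(2S)-1-iodo-5-methyl-2-(prop-1-en-2-yl)hex-4-ene]
Conditions: I2, PPh3, imidazole, CH2Cl2, 0 °C to rt
Reagents that add atoms: iodine, II
Why: Appel-type (Garegg–Samuelsson) iodination, an SN2 displacement at the primary carbon that leaves the neighbouring stereocentre untouched.

**Step 5**
Reactants: 10 phloroglucinol (benzene-1,3,5-triol)
Product: 11 1,3,5-tris(methoxymethoxy)benzene
Conditions: MOMCl, i-Pr2NEt, DMF, 0 °C to rt
Reagents that add atoms: chloromethyl methyl ether (MOMCl), COCCl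
Why: O-alkylation of the three phenols with the α-chloro ether (MOM protection) gives acetal groups that direct the metalations of steps 6 and 7.

**Step 6**
Reactants: 11 1,3,5-tris(methoxymethoxy)benzene (2.2 equiv); 9 (S)-lavandulyl iodide
Product: 14 2-[(2R)-lavandulyl]-1,3,5-tris(methoxymethoxy)benzene, via aryllithium 12 (not isolated), via lithium diarylcuprate 13 (not isolated)
Conditions: n-BuLi, THF, 0 °C; CuI (0.5 equiv per aryllithium), −40 °C; then 9, −20 °C to rt
Reagents that add atoms: none
Why: Directed ortho-metalation between two OMOM groups, then SN2 alkylation of the Gilman diarylcuprate by the primary iodide (Corey–Posner/Whitesides–House coupling); the soft cuprate is chosen to avoid E2 loss of the allylic β-hydrogen, and the stereocentre is not involved.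

**Step 7**
Reactants: 14 2-[(2R)-lavandulyl]-1,3,5-tris(methoxymethoxy)benzene
Product: 16 2-iodo-4-[(2R)-lavandulyl]-1,3,5-tris(methoxymethoxy)benzene, via aryllithium 15 (not isolated)
Conditions: n-BuLi, THF, 0 °C; then I2, −78 °C
Reagents that add atoms: iodine, II
Why: Directed ortho-metalation and iodinolysis: both free ring positions lie between two OMOM groups and are constitutionally equivalent, so a single mono-iodide should form, and the aryllithium should consume iodine far faster than the side-chain alkenes do.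

**Step 8**
Reactants: 16 2-iodo-4-[(2R)-lavandulyl]-1,3,5-tris(methoxymethoxy)benzene
Product: 17 4-iodo-2-[(2R)-lavandulyl]benzene-1,3,5-triol
Conditions: HCl (1.25 M in MeOH), MeOH, rt
Reagents that add atoms: none
Why: Acid-catalysed acetal exchange (MOM cleavage) with methanol taking up the formaldehyde unit; dilute acid at room temperature is chosen so that neither the trisubstituted alkene nor the aryl iodide is protonated.

**Step 9**
Reactants: 17 4-iodo-2-[(2R)-lavandulyl]benzene-1,3,5-triol
Product: 18 2-iodo-6-[(2R)-lavandulyl]-3,5-bis(triisopropylsilyloxy)phenol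
Conditions: TIPSCl (2.1 equiv), imidazole, DMF–CH2Cl2, 0 °C
Reagents that add atoms: triisopropylsilyl chloride (TIPSCl), CC(C)[Si](Cl)(C(C)C)C(C)C
Why: Silyl ether formation under steric control: the hydroxyl flanked by both iodine and the side-chain CH2 is di-ortho-substituted and should resist the bulky chloride, while the two mono-ortho-substituted hydroxyls are silylated.

**Step 10**
Reactants: 19 4-hydroxy-2-methoxybenzaldehyde; 20 malonic acid
Product: 21 (E)-3-(4-hydroxy-2-methoxyphenyl)prop-2-enoic acid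
Conditions: pyridine, piperidine (cat.), 80 °C
Reagents that add atoms: none
Why: Knoevenagel–Doebner condensation, in which decarboxylation of the arylidenemalonic acid should give the (E)-cinnamic acid.

**Step 11**
Reactants: 21 (E)-3-(4-hydroxy-2-methoxyphenyl)prop-2-enoic acid
Product: 23 (E)-3-[2-methoxy-4-(triisopropylsilyloxy)phenyl]prop-2-enoic acid, via silyl ester 22 (not isolated)
Conditions: TIPSCl (2.3 equiv), imidazole, DMF, rt; then AcOH–THF–H2O, rt
Reagents that add atoms: triisopropylsilyl chloride (TIPSCl), CC(C)[Si](Cl)(C(C)C)C(C)C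
Why: Silylation of phenol and carboxyl followed by selective hydrolysis of the silyl ester, which is far more labile than the aryl silyl ether.

**Step 12**
Reactants: 18 2-iodo-6-[(2R)-lavandulyl]-3,5-bis(triisopropylsilyloxy)phenol; 23 (E)-3-[2-methoxy-4-(triisopropylsilyloxy)phenyl]prop-2-enoic acid
Product: 24 2-iodo-6-[(2R)-lavandulyl]-3,5-bis(triisopropylsilyloxy)phenyl (E)-3-[2-methoxy-4-(triisopropylsilyloxy)phenyl]prop-2-enoate
Conditions: DCC, DMAP, CH2Cl2, 0 °C to rt
Reagents that add atoms: none
Why: Steglich esterification, in which the acylpyridinium should be reactive enough for the hindered phenol; this builds the O1–acyl tether that step 13 consumes.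

**Step 13**
Reactants: 24 2-iodo-6-[(2R)-lavandulyl]-3,5-bis(triisopropylsilyloxy)phenyl (E)-3-[2-methoxy-4-(triisopropylsilyloxy)phenyl]prop-2-enoate
Product: 28 (2S)-8-[(2R)-lavandulyl]-2-[2-methoxy-4-(triisopropylsilyloxy)phenyl]-5,7-bis(triisopropylsilyloxy)chroman-4-one, via aryllithium 25 (not isolated), via lithium chalcone phenoxide 26 (not isolated), via 2'-hydroxychalcone 27 (not isolated)
Conditions: n-BuLi (1.05 equiv), toluene–Et2O (5:1), −95 °C; AcOH (1.05 equiv), −78 °C; then 1-[3,5-bis(trifluoromethyl)phenyl]-3-[(9R)-6'-methoxycinchonan-9-yl]thiourea (quinidine-derived, 10 mol %), −30 °C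
Reagents that add atoms: none
Why: Proposed new method: iodine–lithium exchange at the ring A carbon ortho to the ester oxygen is expected to outrun attack of n-BuLi on the cinnamate, and aryllithium 25 then adds to its own ester carbonyl (four-membered alkoxide, 4-exo-trig) and collapses by C–O cleavage, a 1,3 O→C acyl shift that makes the C4–C4a bond and releases O1 as lithium phenoxide 26, whose open chalcone form is the stable one so that no ring closure occurs before protonation. The closest known reaction types are the halogen–metal exchange-induced anionic Fries rearrangement of o-iodoaryl benzoates and the cinchona thiourea-catalysed cyclisation of 2'-hydroxychalcones to flavanones, joined here in one flask and applied to a cinnamate ester. After protonation to 27 the tertiary amine of the catalyst should activate the phenol while the thiourea binds the ketone oxygen, and ring C closes by 6-endo-trig oxa-Michael addition of O1 to C2. The new C2 stereocentre is set by the catalyst, which is expected to expose one enone face to the phenoxide, the remote lavandulyl centre having no say. Regiochemistry needs no further control because the only free phenol is the one that carried the acyl group (the 5- and 7-oxygens are silylated), so the 8-lavandulyl and not the 6-lavandulyl chromanone must form; 1,2- over 1,4-attack of the aryllithium is secured by the four-centre proximity of the ester carbonyl and by the hard lithium reagent in a weakly coordinating solvent at −95 °C.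

**Step 14**
Reactants: 28 (2S)-8-[(2R)-lavandulyl]-2-[2-methoxy-4-(triisopropylsilyloxy)phenyl]-5,7-bis(triisopropylsilyloxy)chroman-4-one
Product: 29 leachianone A
Conditions: HF·pyridine, pyridine, THF, 0 °C
Reagents that add atoms: none
Why: Fluoride-mediated cleavage of the three aryl silyl ethers with a buffered reagent that should be neither basic enough to open ring C by retro-oxa-Michael reaction nor acidic enough to cyclise the lavandulyl group onto the 7-hydroxyl, so both stereocentres are kept.

**Compound list**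
1 | (S)-4-benzyloxazolidin-2-one | O=C1OC[C@H](Cc2ccccc2)N1 | starting material
2 | 3-methylbut-2-enoyl chloride | CC(C)=CC(=O)Cl | starting material
3 | lithium (S)-4-benzyl-2-oxooxazolidin-3-ide (in situ) | [Li+].O=C1OC[C@H](Cc2ccccc2)[N-]1 | intermediate
4 | (S)-4-benzyl-3-(3-methylbut-2-enoyl)oxazolidin-2-one | CC(C)=CC(=O)N1[C@@H](Cc2ccccc2)COC1=O | intermediate
5 | prenyl bromide (1-bromo-3-methylbut-2-ene) | CC(C)=CCBr | starting material
6 | sodium (Z)-dienolate of 4 (in situ) | C=C(C)/C=C(\[O-])N1[C@@H](Cc2ccccc2)COC1=O.[Na+] | intermediate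
7 | (S)-4-benzyl-3-[(2S)-5-methyl-2-(prop-1-en-2-yl)hex-4-enoyl]oxazolidin-2-one | C=C(C)[C@H](CC=C(C)C)C(=O)N1[C@@H](Cc2ccccc2)COC1=O | intermediate
8 | (S)-lavandulol, (2S)-5-methyl-2-(prop-1-en-2-yl)hex-4-en-1-ol | C=C(C)[C@H](CC=C(C)C)CO | intermediate
9 | (S)-lavandulyl iodide, (2S)-1-iodo-5-methyl-2-(prop-1-en-2-yl)hex-4-ene | C=C(C)[C@H](CC=C(C)C)CI | intermediate
10 | phloroglucinol | Oc1cc(O)cc(O)c1 | starting material
11 | 1,3,5-tris(methoxymethoxy)benzene | COCOc1cc(OCOC)cc(OCOC)c1 | intermediate
12 | 2,4,6-tris(methoxymethoxy)phenyllithium (in situ) | [Li]c1c(OCOC)cc(OCOC)cc1OCOC | intermediate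
13 | lithium bis[2,4,6-tris(methoxymethoxy)phenyl]cuprate (in situ) | [Li+].COCOc1cc(OCOC)cc(OCOC)c1[Cu-]c1c(OCOC)cc(OCOC)cc1OCOC | intermediate
14 | 2-[(2R)-lavandulyl]-1,3,5-tris(methoxymethoxy)benzene | C=C(C)[C@H](CC=C(C)C)Cc1c(OCOC)cc(OCOC)cc1OCOC | intermediate
15 | 3-[(2R)-lavandulyl]-2,4,6-tris(methoxymethoxy)phenyllithium (in situ) | C=C(C)[C@H](CC=C(C)C)Cc1c(OCOC)cc(OCOC)c([Li])c1OCOC | intermediate
16 | 2-iodo-4-[(2R)-lavandulyl]-1,3,5-tris(methoxymethoxy)benzene | C=C(C)[C@H](CC=C(C)C)Cc1c(OCOC)cc(OCOC)c(I)c1OCOC | intermediate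
17 | 4-iodo-2-[(2R)-lavandulyl]benzene-1,3,5-triol | C=C(C)[C@H](CC=C(C)C)Cc1c(O)cc(O)c(I)c1O | intermediate
18 | 2-iodo-6-[(2R)-lavandulyl]-3,5-bis(triisopropylsilyloxy)phenol | C=C(C)[C@H](CC=C(C)C)Cc1c(O[Si](C(C)C)(C(C)C)C(C)C)cc(O[Si](C(C)C)(C(C)C)C(C)C)c(I)c1O | intermediate
19 | 4-hydroxy-2-methoxybenzaldehyde | COc1cc(O)ccc1C=O | starting material
20 | malonic acid | OC(=O)CC(=O)O | starting material
21 | (E)-3-(4-hydroxy-2-methoxyphenyl)prop-2-enoic acid | COc1cc(O)ccc1/C=C/C(=O)O | intermediate
22 | triisopropylsilyl (E)-3-[2-methoxy-4-(triisopropylsilyloxy)phenyl]prop-2-enoate (in situ) | COc1cc(O[Si](C(C)C)(C(C)C)C(C)C)ccc1/C=C/C(=O)O[Si](C(C)C)(C(C)C)C(C)C | intermediate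
23 | (E)-3-[2-methoxy-4-(triisopropylsilyloxy)phenyl]prop-2-enoic acid | COc1cc(O[Si](C(C)C)(C(C)C)C(C)C)ccc1/C=C/C(=O)O | intermediate
24 | 2-iodo-6-[(2R)-lavandulyl]-3,5-bis(triisopropylsilyloxy)phenyl (E)-3-[2-methoxy-4-(triisopropylsilyloxy)phenyl]prop-2-enoate | C=C(C)[C@H](CC=C(C)C)Cc1c(O[Si](C(C)C)(C(C)C)C(C)C)cc(O[Si](C(C)C)(C(C)C)C(C)C)c(I)c1OC(=O)/C=C/c1ccc(O[Si](C(C)C)(C(C)C)C(C)C)cc1OC | intermediate
25 | 2-lithio analogue of 24 (lithium in place of iodine, in situ) | C=C(C)[C@H](CC=C(C)C)Cc1c(O[Si](C(C)C)(C(C)C)C(C)C)cc(O[Si](C(C)C)(C(C)C)C(C)C)c([Li])c1OC(=O)/C=C/c1ccc(O[Si](C(C)C)(C(C)C)C(C)C)cc1OC | intermediate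
26 | lithium 2-[(E)-3-[2-methoxy-4-(triisopropylsilyloxy)phenyl]prop-2-enoyl]-6-[(2R)-lavandulyl]-3,5-bis(triisopropylsilyloxy)phenoxide (in situ) | C=C(C)[C@H](CC=C(C)C)Cc1c(O[Si](C(C)C)(C(C)C)C(C)C)cc(O[Si](C(C)C)(C(C)C)C(C)C)c(C(=O)/C=C/c2ccc(O[Si](C(C)C)(C(C)C)C(C)C)cc2OC)c1[O-].[Li+] | intermediate
27 | (E)-1-[2-hydroxy-3-[(2R)-lavandulyl]-4,6-bis(triisopropylsilyloxy)phenyl]-3-[2-methoxy-4-(triisopropylsilyloxy)phenyl]prop-2-en-1-one (in situ) | C=C(C)[C@H](CC=C(C)C)Cc1c(O[Si](C(C)C)(C(C)C)C(C)C)cc(O[Si](C(C)C)(C(C)C)C(C)C)c(C(=O)/C=C/c2ccc(O[Si](C(C)C)(C(C)C)C(C)C)cc2OC)c1O | intermediate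
28 | (2S)-8-[(2R)-lavandulyl]-2-[2-methoxy-4-(triisopropylsilyloxy)phenyl]-5,7-bis(triisopropylsilyloxy)chroman-4-one | C=C(C)[C@H](CC=C(C)C)Cc1c(O[Si](C(C)C)(C(C)C)C(C)C)cc(O[Si](C(C)C)(C(C)C)C(C)C)c2c1O[C@H](c1ccc(O[Si](C(C)C)(C(C)C)C(C)C)cc1OC)CC2=O | intermediate
29 | leachianone A, (2S)-5,7-dihydroxy-2-(4-hydroxy-2-methoxyphenyl)-8-[(2R)-lavandulyl]chroman-4-one | C=C(C)[C@H](CC=C(C)C)Cc1c(O)cc(O)c2c1O[C@H](c1ccc(O)cc1OC)CC2=O | target

**Step count and risks**
Total: 14 steps. Longest linear sequence: 11 steps (steps 1–4, 6–9, 12–14).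

Step 13. The catalysed ring closure may show low facial selectivity on this hindered, electron-rich chalcone, or the selectivity may erode through reversible ring opening. The fallback sets out from 24 and returns at 28. Only the first half of step 13 is run (n-BuLi, −95 °C, aqueous quench) and chalcone 27 is isolated. Conjugate borylation of 27 with bis(pinacolato)diboron and MeOH (CuCl, NaOt-Bu, the Josiphos enantiomer that delivers the R product) should give (3R)-1-[2-hydroxy-3-[(2R)-lavandulyl]-4,6-bis(triisopropylsilyloxy)phenyl]-3-[2-methoxy-4-(triisopropylsilyloxy)phenyl]-3-(4,4,5,5-tetramethyl-1,3,2-dioxaborolan-2-yl)propan-1-one F1. Oxidation with NaBO3 with retention should give the (3R)-3-hydroxy ketone F2. Mitsunobu closure (PPh3, DIAD) of the phenol onto the carbinol carbon with inversion should give 28.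

Step 6. The β-branched iodide may undergo E2 elimination of its allylic β-hydrogen, or the hindered aryl group may transfer sluggishly. The fallback sets out from 11 and 9 and returns at 14, with the roles of the partners reversed. Aryllithium 12 is quenched with I2 to give 2-iodo-1,3,5-tris(methoxymethoxy)benzene F3. Iodide 9 is converted by iodine–lithium exchange (t-BuLi, Et2O–pentane, −78 °C) into [(2S)-5-methyl-2-(prop-1-en-2-yl)hex-4-en-1-yl]lithium F4 and then with ZnCl2 into [(2S)-5-methyl-2-(prop-1-en-2-yl)hex-4-en-1-yl]zinc chloride F5. Negishi coupling of F5 with F3 (Pd(OAc)2, SPhos, THF, rt) should give 14.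

Step 9. Steric discrimination among the three hydroxyls may be incomplete, and the air-sensitive iodotriol may degrade. The fallback sets out from 14 and returns at 18, with iodine introduced last so that no aryl iodide meets acid. HCl in MeOH converts 14 into 2-[(2R)-lavandulyl]benzene-1,3,5-triol F6. TIPSCl and imidazole should silylate first the unhindered hydroxyl para to the side chain, giving 2-[(2R)-lavandulyl]-5-(triisopropylsilyloxy)benzene-1,3-diol F7. A second silylation at one of the two equivalent remaining hydroxyls (statistical, with recycling of under- and over-silylated material) should give 2-[(2R)-lavandulyl]-3,5-bis(triisopropylsilyloxy)phenol F8. Ortho-iodination of F8 with the I2–morpholine complex, at the only ring position not shielded by two silyloxy groups, should give 18.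

**Further compounds**
F1 | step 13 | (3R)-1-[2-hydroxy-3-[(2R)-lavandulyl]-4,6-bis(triisopropylsilyloxy)phenyl]-3-[2-methoxy-4-(triisopropylsilyloxy)phenyl]-3-(4,4,5,5-tetramethyl-1,3,2-dioxaborolan-2-yl)propan-1-one | C=C(C)[C@H](CC=C(C)C)Cc1c(O[Si](C(C)C)(C(C)C)C(C)C)cc(O[Si](C(C)C)(C(C)C)C(C)C)c(C(=O)C[C@@H](B2OC(C)(C)C(C)(C)O2)c2ccc(O[Si](C(C)C)(C(C)C)C(C)C)cc2OC)c1O
F2 | step 13 | (3R)-3-hydroxy-1-[2-hydroxy-3-[(2R)-lavandulyl]-4,6-bis(triisopropylsilyloxy)phenyl]-3-[2-methoxy-4-(triisopropylsilyloxy)phenyl]propan-1-one | C=C(C)[C@H](CC=C(C)C)Cc1c(O[Si](C(C)C)(C(C)C)C(C)C)cc(O[Si](C(C)C)(C(C)C)C(C)C)c(C(=O)C[C@@H](O)c2ccc(O[Si](C(C)C)(C(C)C)C(C)C)cc2OC)c1O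
F3 | step 6 | 2-iodo-1,3,5-tris(methoxymethoxy)benzene | COCOc1cc(OCOC)c(I)c(OCOC)c1
F4 | step 6 | [(2S)-5-methyl-2-(prop-1-en-2-yl)hex-4-en-1-yl]lithium | C=C(C)[C@H](CC=C(C)C)C[Li]
F5 | step 6 | [(2S)-5-methyl-2-(prop-1-en-2-yl)hex-4-en-1-yl]zinc chloride | C=C(C)[C@H](CC=C(C)C)C[Zn]Cl
F6 | step 9 | 2-[(2R)-lavandulyl]benzene-1,3,5-triol | C=C(C)[C@H](CC=C(C)C)Cc1c(O)cc(O)cc1O
F7 | step 9 | 2-[(2R)-lavandulyl]-5-(triisopropylsilyloxy)benzene-1,3-diol | C=C(C)[C@H](CC=C(C)C)Cc1c(O)cc(O[Si](C(C)C)(C(C)C)C(C)C)cc1O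
F8 | step 9 | 2-[(2R)-lavandulyl]-3,5-bis(triisopropylsilyloxy)phenol | C=C(C)[C@H](CC=C(C)C)Cc1c(O[Si](C(C)C)(C(C)C)C(C)C)cc(O[Si](C(C)C)(C(C)C)C(C)C)cc1O
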